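The six-membered ring is disconnected at its alkene: removing C2 and C3 leaves C1 (ketone), C6 (quaternary ester carbon), C5 (carbinol) and C4 (methylene) in a row, which is the substitution pattern of a 2-acyloxy-3-alkoxycyclobutanone. The key step exploits this C1–C6–C5–C4 array of the cyclohexenone ring: a [2+2] cycloaddition of methyl(aroyloxy)ketene, generated from an O-aroyl-lactoyl chloride in which the hindered orsellinate ester already exists, with the vinyl ether of a chiral 1-arylethanol forms C5–C6, a temporary C1–C4 bond and both stereocentres in one operation. Nickel-catalysed insertion of an alkyne into C1–C4 then supplies C2 and C3.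

Key step: step 8

Remark on numbering: C1 ketone, C2 methyl-bearing alkene carbon, C3 side-chain-bearing alkene carbon, C4 CH2, C5 CH–O, C6 C(CH3)(O-aroyl).

Assumption: the lactic-acid carbon becomes the sp2 ketene carbon in the key step, so the ketene precursor and the compounds leading to it are carried as racemates (either enantiomer gives the same ketene). Racemic 1,2-epoxypentane is used, so the alkyne and the two ring-expanded intermediates that still hold the side-chain carbinol carbon are mixtures of both epimers at that carbon until it is oxidised.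

Step 1
Reactants: 1 orsellinic acid (2,4-dihydroxy-6-methylbenzoic acid); 2 tert-butyl 2-bromopropanoate (racemic)
Product: 3 tert-butyl 2-[(2,4-dihydroxy-6-methylbenzoyl)oxy]propanoate (racemic)
Conditions: KHCO3, DMF, rt → 40 °C
Reagents that add atoms: none
Why: Carboxylate O-alkylation (SN2 at an activated α-bromo ester) builds the hindered ester by attack of oxygen on carbon, so no acyl substitution at the doubly ortho-substituted carbonyl is needed, and hydrogencarbonate ionises only the carboxylic acid, leaving both phenols untouched.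

Step 2
Reactants: 3 tert-butyl 2-[(2,4-dihydroxy-6-methylbenzoyl)oxy]propanoate
Product: 4 tert-butyl 2-{[2,4-bis(benzyloxy)-6-methylbenzoyl]oxy}propanoate (racemic)
Conditions: BnBr, K2CO3, DMF, 50 °C
Reagents that add atoms: benzyl bromide, BrCc1ccccc1
Why: Williamson etherification of both phenols (the hydrogen-bonded ortho phenol needs gentle warming); both esters are inert to carbonate and no position is open to elimination.

Step 3
Reactants: 4 tert-butyl 2-{[2,4-bis(benzyloxy)-6-methylbenzoyl]oxy}propanoate
Product: 5 2-{[2,4-bis(benzyloxy)-6-methylbenzoyl]oxy}propanoic acid (racemic)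
Conditions: TFA, CH2Cl2, 0 °C → rt
Reagents that add atoms: none
Why: Acidolysis of the tert-butyl ester (loss of the tert-butyl cation as isobutene) should be selective, since the secondary aryl ester and the aryl benzyl ethers tolerate brief exposure to TFA.

Step 4
Reactants: 5 2-{[2,4-bis(benzyloxy)-6-methylbenzoyl]oxy}propanoic acid
Product: 6 2-{[2,4-bis(benzyloxy)-6-methylbenzoyl]oxy}propanoyl chloride (racemic, ketene precursor; used crude)
Conditions: (COCl)2, DMF (cat.), CH2Cl2, 0 °C → rt, then evaporation
Reagents that add atoms: oxalyl chloride, O=C(Cl)C(Cl)=O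
Why: Acid chloride formation through the Vilsmeier-type chloroiminium species under mild conditions that leave the benzoate ester and benzyl ethers intact.

Step 5
Reactants: 7 (S)-1-(2,4,6-triisopropylphenyl)ethanol
Product: 8 (S)-1-(2,4,6-triisopropylphenyl)ethyl vinyl ether
Conditions: [Ir(cod)Cl]2 (cat.), Na2CO3, vinyl acetate, toluene, 100 °C
Reagents that add atoms: vinyl acetate, C=COC(C)=O
Why: Iridium-catalysed transfer vinylation from vinyl acetate (addition–elimination at the coordinated vinyl ester) is irreversible and works on hindered secondary alcohols; the carbinol C–O bond is not broken, so the (S) centre is retained.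

Step 6
Reactants: 9 propyne; 10 1,2-epoxypentane (racemic)
Product: 12 oct-2-yn-5-ol (racemic), via 1-propynyllithium 11 (not isolated)
Conditions: n-BuLi, THF, −78 °C; BF3·OEt2, then 10, −78 °C; aq. HCl work-up
Reagents that add atoms: none
Why: The lithium acetylide opens the BF3-activated epoxide by SN2 attack at the unsubstituted carbon (Lewis-acid-promoted epoxide alkynylation), giving the homopropargylic alcohol.

Step 7
Reactants: 12 oct-2-yn-5-ol
Product: 13 tert-butyl(dimethyl)(oct-2-yn-5-yloxy)silane (racemic)
Conditions: TBSCl, imidazole, DMF, rt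
Reagents that add atoms: tert-butyldimethylsilyl chloride, CC(C)(C)[Si](C)(C)Cl
Why: Standard imidazole-mediated silylation of a secondary alcohol; the silyl ether is inert to zerovalent nickel and is later removed without base.

Step 8
Reactants: 6 2-{[2,4-bis(benzyloxy)-6-methylbenzoyl]oxy}propanoyl chloride (in excess); 8 (S)-1-(2,4,6-triisopropylphenyl)ethyl vinyl ether
Product: 15 (2R,3S)-2-{[2,4-bis(benzyloxy)-6-methylbenzoyl]oxy}-2-methyl-3-[(S)-1-(2,4,6-triisopropylphenyl)ethoxy]cyclobutan-1-one (methyl cis to the alkoxy group), via methyl(aroyloxy)ketene 14 (not isolated)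
Conditions: Et3N (slow addition), toluene, rt → 50 °C
Reagents that add atoms: none
Why: Et3N removes HCl from 6 to give ketene 14; the CH2 terminus of 8 (C4) attacks the ketene carbonyl carbon (C1) in the plane of the ketene substituents, and the developing oxocarbenium–enolate pair closes by bonding of the enolate carbon C6 to the oxocarbenium carbon C5 (one strongly asynchronous [2+2] event or a short-lived zwitterion). The closest known reaction type is the [2+2] cycloaddition of alkyl(halo)ketenes and acyloxyketenes, made in situ from acid chlorides and Et3N, with vinyl ethers, which gives 3-alkoxycyclobutanones. The four-membered ring is closed in 4-exo-trig fashion (C6 onto the C5=O+ carbon), the only mode open to this 1,4-dipole. C5 is set by the auxiliary: in the s-trans enol ether conformer with the carbinol C–H in the π-plane the triisopropylphenyl group covers one face, so C6 should bond to the other and C5 should become (S). C6 is set relative to C5 by the tendency of unsymmetrical ketenes to place the larger substituent (methyl, compared with the single ester oxygen) cis to the substituent on the neighbouring ring carbon, which puts aroyloxy trans to alkoxy and makes C6 (R). The step needs regio-, cis/trans and facial selectivity, secured in turn by the polarity of the enol ether, by the size difference at the ketene carbon (best expressed in a non-polar solvent) and by the auxiliary; every unwanted isomer is a diastereomer of 15 and should be removable by chromatography, and slow base addition keeps ketene self-condensation down.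

Step 9
Reactants: 15 the cyclobutanone; 13 tert-butyl(dimethyl)(oct-2-yn-5-yloxy)silane
Product: 16 (1R,6S)-4-{2-[(tert-butyldimethylsilyl)oxy]pentyl}-1,3-dimethyl-2-oxo-6-[(S)-1-(2,4,6-triisopropylphenyl)ethoxy]cyclohex-3-en-1-yl 2,4-bis(benzyloxy)-6-methylbenzoate (both epimers at the silyloxy carbon)
Conditions: Ni(cod)2 (10 mol %), PCy3 (20 mol %), 13 added slowly, toluene, 100 °C
Reagents that add atoms: none
Why: Zerovalent nickel couples the C1 carbonyl and the alkyne oxidatively (C1–C2 bond at the methyl-bearing alkyne carbon, the bulkier β-silyloxyalkyl end next to nickel), β-carbon elimination opens the strained ring at the less substituted C1–C4 bond and C(sp2)–C(sp3) reductive elimination forms C3–C4, which is the known nickel-catalysed intermolecular alkyne insertion into cyclobutanones; C5 and C6 are spectators and keep their configuration.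

Step 10
Reactants: 16 the silyl ether
Product: 17 (1R,6S)-4-(2-hydroxypentyl)-1,3-dimethyl-2-oxo-6-[(S)-1-(2,4,6-triisopropylphenyl)ethoxy]cyclohex-3-en-1-yl 2,4-bis(benzyloxy)-6-methylbenzoate (both epimers at the carbinol carbon)
Conditions: HF·pyridine, pyridine, THF, 0 °C → rt
Reagents that add atoms: none
Why: Fluoride-mediated desilylation under buffered, weakly acidic conditions should spare the acid-labile benzylic ether and the esters and avoids the base that could trigger vinylogous elimination of the C5 alkoxy group.

Step 11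
Reactants: 17 the side-chain alcohol
Product: 18 (1R,6S)-1,3-dimethyl-2-oxo-4-(2-oxopentyl)-6-[(S)-1-(2,4,6-triisopropylphenyl)ethoxy]cyclohex-3-en-1-yl 2,4-bis(benzyloxy)-6-methylbenzoate
Conditions: Dess–Martin periodinane, CH2Cl2, 0 °C → rt
Reagents that add atoms: none
Why: Dess–Martin oxidation of the only free hydroxyl group (the C5 oxygen still carries the auxiliary) converges both epimers to one ketone under near-neutral conditions.

Step 12
Reactants: 18 the diketone
Product: 19 (1R,6S)-6-hydroxy-1,3-dimethyl-2-oxo-4-(2-oxopentyl)cyclohex-3-en-1-yl 2,4-bis(benzyloxy)-6-methylbenzoate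
Conditions: TFA, CH2Cl2, 0 °C
Reagents that add atoms: none
Why: Acid-catalysed SN1/E1 cleavage of the 1-arylethyl ether ionises at the benzylic carbon, so the C5–O bond is untouched and C5 keeps its configuration; it is done while the phenols are still benzylated so that the released cation (lost as the styrene) cannot alkylate a free resorcinol ring.

Step 13
Reactants: 19 the dibenzyl ether
Product: 20 talarophilone, (1R,6S)-6-hydroxy-1,3-dimethyl-2-oxo-4-(2-oxopentyl)cyclohex-3-en-1-yl 2,4-dihydroxy-6-methylbenzoate
Conditions: H2 (1 atm), Pd/C (palladium on carbon), EtOAc, rt, stopped after uptake of two equivalents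
Reagents that add atoms: none
Why: Catalytic hydrogenolysis of the two aryl benzyl ethers should be fast compared with hydrogenation of the hindered tetrasubstituted enone, and nothing else in the molecule is hydrogenolysed.

Compound list
1 | orsellinic acid (2,4-dihydroxy-6-methylbenzoic acid) | Cc1cc(O)cc(O)c1C(=O)O | starting material
2 | tert-butyl 2-bromopropanoate (racemic) | CC(Br)C(=O)OC(C)(C)C | starting material
3 | tert-butyl 2-[(2,4-dihydroxy-6-methylbenzoyl)oxy]propanoate (racemic) | CC(OC(=O)c1c(C)cc(O)cc1O)C(=O)OC(C)(C)C | intermediate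
4 | tert-butyl 2-{[2,4-bis(benzyloxy)-6-methylbenzoyl]oxy}propanoate (racemic) | CC(OC(=O)c1c(C)cc(OCc2ccccc2)cc1OCc1ccccc1)C(=O)OC(C)(C)C | intermediate
5 | 2-{[2,4-bis(benzyloxy)-6-methylbenzoyl]oxy}propanoic acid (racemic) | CC(OC(=O)c1c(C)cc(OCc2ccccc2)cc1OCc1ccccc1)C(=O)O | intermediate
6 | 2-{[2,4-bis(benzyloxy)-6-methylbenzoyl]oxy}propanoyl chloride (racemic) | CC(OC(=O)c1c(C)cc(OCc2ccccc2)cc1OCc1ccccc1)C(Cl)=O | intermediate
7 | (S)-1-(2,4,6-triisopropylphenyl)ethanol | C[C@H](O)c1c(C(C)C)cc(C(C)C)cc1C(C)C | starting material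
8 | (S)-1-(2,4,6-triisopropylphenyl)ethyl vinyl ether | C=CO[C@@H](C)c1c(C(C)C)cc(C(C)C)cc1C(C)C | intermediate
9 | propyne | CC#C | starting material
10 | 1,2-epoxypentane (racemic) | CCCC1CO1 | starting material
11 | 1-propynyllithium | [Li]C#CC | intermediate (not isolated)
12 | oct-2-yn-5-ol (racemic) | CC#CCC(O)CCC | intermediate
13 | tert-butyl(dimethyl)(oct-2-yn-5-yloxy)silane (racemic) | CC#CCC(CCC)O[Si](C)(C)C(C)(C)C | intermediate
14 | methyl(aroyloxy)ketene, 1-oxoprop-1-en-2-yl 2,4-bis(benzyloxy)-6-methylbenzoate | CC(OC(=O)c1c(C)cc(OCc2ccccc2)cc1OCc1ccccc1)=C=O | intermediate (not isolated)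
15 | (2R,3S)-2-{[2,4-bis(benzyloxy)-6-methylbenzoyl]oxy}-2-methyl-3-[(S)-1-(2,4,6-triisopropylphenyl)ethoxy]cyclobutan-1-one | O=C1[C@](C)(OC(=O)c2c(C)cc(OCc3ccccc3)cc2OCc2ccccc2)[C@@H](O[C@@H](C)c2c(C(C)C)cc(C(C)C)cc2C(C)C)C1 | intermediate
16 | (1R,6S)-4-{2-[(tert-butyldimethylsilyl)oxy]pentyl}-1,3-dimethyl-2-oxo-6-[(S)-1-(2,4,6-triisopropylphenyl)ethoxy]cyclohex-3-en-1-yl 2,4-bis(benzyloxy)-6-methylbenzoate (epimers at the silyloxy carbon) | CCCC(O[Si](C)(C)C(C)(C)C)CC1=C(C)C(=O)[C@](C)(OC(=O)c2c(C)cc(OCc3ccccc3)cc2OCc2ccccc2)[C@@H](O[C@@H](C)c2c(C(C)C)cc(C(C)C)cc2C(C)C)C1 | intermediate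
17 | (1R,6S)-4-(2-hydroxypentyl)-1,3-dimethyl-2-oxo-6-[(S)-1-(2,4,6-triisopropylphenyl)ethoxy]cyclohex-3-en-1-yl 2,4-bis(benzyloxy)-6-methylbenzoate (epimers at the carbinol carbon) | CCCC(O)CC1=C(C)C(=O)[C@](C)(OC(=O)c2c(C)cc(OCc3ccccc3)cc2OCc2ccccc2)[C@@H](O[C@@H](C)c2c(C(C)C)cc(C(C)C)cc2C(C)C)C1 | intermediate
18 | (1R,6S)-1,3-dimethyl-2-oxo-4-(2-oxopentyl)-6-[(S)-1-(2,4,6-triisopropylphenyl)ethoxy]cyclohex-3-en-1-yl 2,4-bis(benzyloxy)-6-methylbenzoate | CCCC(=O)CC1=C(C)C(=O)[C@](C)(OC(=O)c2c(C)cc(OCc3ccccc3)cc2OCc2ccccc2)[C@@H](O[C@@H](C)c2c(C(C)C)cc(C(C)C)cc2C(C)C)C1 | intermediate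
19 | (1R,6S)-6-hydroxy-1,3-dimethyl-2-oxo-4-(2-oxopentyl)cyclohex-3-en-1-yl 2,4-bis(benzyloxy)-6-methylbenzoate | CCCC(=O)CC1=C(C)C(=O)[C@](C)(OC(=O)c2c(C)cc(OCc3ccccc3)cc2OCc2ccccc2)[C@@H](O)C1 | intermediate
20 | talarophilone, (1R,6S)-6-hydroxy-1,3-dimethyl-2-oxo-4-(2-oxopentyl)cyclohex-3-en-1-yl 2,4-dihydroxy-6-methylbenzoate | CCCC(=O)CC1=C(C)C(=O)[C@](C)(OC(=O)c2c(C)cc(O)cc2O)[C@@H](O)C1 | target

Total step count: 13. Longest linear sequence: 10 steps (steps 1–4 and 8–13); steps 5 and 6–7 are side branches.

Steps most likely to fail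

Step 8. The ketene may be consumed by self-condensation faster than the sterically shielded enol ether intercepts it. The enol ether also lacks a cis β-substituent, so it may react through more than one conformer and facial discrimination may be weak. The fallback sets out from 6 and comes back to the route at 20. The cycloaddition is run with commercial benzyl vinyl ether (C=COCc1ccccc1), a small and more nucleophilic partner, under the conditions of step 8. The racemic methyl-cis cyclobutanone is resolved by preparative chromatography on a chiral stationary phase to give (1R,2S)-2-(benzyloxy)-1-methyl-4-oxocyclobutyl 2,4-bis(benzyloxy)-6-methylbenzoate F1. This is taken through the nickel-catalysed insertion of 13 to the silyl ether F2, HF·pyridine desilylation to the side-chain alcohol F3 and Dess–Martin oxidation to the diketone F4, as in steps 9–11. One hydrogenolysis (H2, Pd/C, EtOAc) of all three benzyl ethers of F4 then gives 20, so the acidolysis step is not needed.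

Step 9. Oxidative cyclisation at a carbonyl flanked by the quaternary carbon may be slow, so that alkyne oligomerisation competes. The two alkyne termini (methyl against a β-branched primary alkyl) may not be told apart well, giving the regioisomeric enone, and the alkylnickel intermediate at C4 may lose the C5 alkoxide. The fallback sets out from 12 and 15 and comes back at 18. Alcohol 12 is oxidised with Dess–Martin periodinane to oct-2-yn-5-one F5, which is enolised towards the propargylic position and silylated (TBSOTf, Et3N, CH2Cl2, −78 °C) to the conjugated enyne (Z)-tert-butyl(dimethyl)(oct-4-en-2-yn-5-yloxy)silane F6. Conjugated enynes are known to enter nickel-mediated oxidative cyclisation with carbonyl groups more readily and with the alkenyl-bearing alkyne carbon bound to nickel, which fixes the methyl-bearing carbon on C1. Insertion into 15 under the conditions of step 9 should give the silyl dienol ether F7. Its mild hydrolysis (HF·pyridine, wet THF) unveils the side-chain ketone and gives 18, replacing steps 10 and 11.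

Step 13. Over-reduction may occur: hydrogen may add to the C2=C3 double bond or to a ketone before both benzyl groups are gone. The fallback sets out from 19 and comes back at 20 and makes no new compound (F0). It is a non-reductive Lewis-acid debenzylation with BCl3 and pentamethylbenzene as cation scavenger in CH2Cl2 at −78 °C, which cleaves aryl benzyl ethers and leaves alkenes, ketones and esters alone.

Further compounds
F1 | step 8 | (1R,2S)-2-(benzyloxy)-1-methyl-4-oxocyclobutyl 2,4-bis(benzyloxy)-6-methylbenzoate | O=C1[C@](C)(OC(=O)c2c(C)cc(OCc3ccccc3)cc2OCc2ccccc2)[C@@H](OCc2ccccc2)C1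
F2 | step 8 | (1R,6S)-6-(benzyloxy)-4-{2-[(tert-butyldimethylsilyl)oxy]pentyl}-1,3-dimethyl-2-oxocyclohex-3-en-1-yl 2,4-bis(benzyloxy)-6-methylbenzoate (epimers at the silyloxy carbon) | CCCC(O[Si](C)(C)C(C)(C)C)CC1=C(C)C(=O)[C@](C)(OC(=O)c2c(C)cc(OCc3ccccc3)cc2OCc2ccccc2)[C@@H](OCc2ccccc2)C1
F3 | step 8 | (1R,6S)-6-(benzyloxy)-4-(2-hydroxypentyl)-1,3-dimethyl-2-oxocyclohex-3-en-1-yl 2,4-bis(benzyloxy)-6-methylbenzoate (epimers at the carbinol carbon) | CCCC(O)CC1=C(C)C(=O)[C@](C)(OC(=O)c2c(C)cc(OCc3ccccc3)cc2OCc2ccccc2)[C@@H](OCc2ccccc2)C1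
F4 | step 8 | (1R,6S)-6-(benzyloxy)-1,3-dimethyl-2-oxo-4-(2-oxopentyl)cyclohex-3-en-1-yl 2,4-bis(benzyloxy)-6-methylbenzoate | CCCC(=O)CC1=C(C)C(=O)[C@](C)(OC(=O)c2c(C)cc(OCc3ccccc3)cc2OCc2ccccc2)[C@@H](OCc2ccccc2)C1
F5 | step 9 | oct-2-yn-5-one | CC#CCC(=O)CCC
F6 | step 9 | (Z)-tert-butyl(dimethyl)(oct-4-en-2-yn-5-yloxy)silane | CC#C/C=C(/CCC)O[Si](C)(C)C(C)(C)C
F7 | step 9 | (1R,6S)-4-{(Z)-2-[(tert-butyldimethylsilyl)oxy]pent-1-en-1-yl}-1,3-dimethyl-2-oxo-6-[(S)-1-(2,4,6-triisopropylphenyl)ethoxy]cyclohex-3-en-1-yl 2,4-bis(benzyloxy)-6-methylbenzoate | CCC/C(O[Si](C)(C)C(C)(C)C)=C/C1=C(C)C(=O)[C@](C)(OC(=O)c2c(C)cc(OCc3ccccc3)cc2OCc2ccccc2)[C@@H](O[C@@H](C)c2c(C(C)C)cc(C(C)C)cc2C(C)C)C1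
F0 | step 13 | none | none
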